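**Plan**

- Retrosynthesis: the anisoate ester and the C8–C9 epoxide oxygen are removed first, then the C8–CH3 bond (alkenyl triflate), the C6–O and C5–H bonds (C5=C6 olefin) and the C4–isopropyl bond. The core cut is C1–C2, made while an extra bond C4–C9 is restored. The resulting bicycle is cut at C8–C9 (aldol) and C5–C6 (Michael) to cyclopentane-1,3-dione and acrolein.
- Enabling feature: in the hydroazulene, C4 and C9 are 1,3-related across C5 and flank the C10–C1 edge of the seven-membered ring. A bond C4–C9 turns the core into a bicyclo[3.2.1]oct-6-ene (one-carbon bridge C4, etheno bridge C1=C10, three-carbon bridge C6–C7–C8). Its C4 vinyl carbinol and etheno bridge form a 3-hydroxy-1,5-diene, and a C8 carbonyl next to C9 marks C4–C9 as the bond that breaks.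
- Forward order of rings: five-membered ring C4/C5/C1/C10/C9 (bought as the dione), then six-membered ring C4–C5–C6–C7–C8–C9 by Michael/aldol, then a charge-accelerated [3,3] shift that closes the cyclopentanone (C1–C2) and opens the bicycle to the cycloheptenone.
- Stereochemistry: C5/C9 from an amino-acid-catalysed desymmetrising aldol; C1 from C5 through the suprafacial [3,3] shift, with a phenylsulfanyl group on C5 that locks C5 and later becomes the C5=C6 olefin; C4 by addition anti to SPh; C5–H and C6–O by syn hydroboration anti to the angular methyl; the epoxide by C6–OH-directed epoxidation.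

Key step: step 9

Locants: all intermediates carry the core numbers of the target (C1 quaternary ring-fusion carbon with CH3, C2, C3, C4 isopropyl carbinol, C5 ring-fusion CH, C6 ester carbinol, C7, C8 methyl-bearing epoxide carbon, C9, C10); α is the face of the C1 methyl, β the other face.

Assumption: the L-configured proline catalyst of step 3 is taken to give 6 as drawn (its antipode would be used otherwise), and the C8 carbinol configuration shown for 6–11 is the expected one but is erased by the oxidation in step 8.

**Route**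

Step 1
Reactants: 1 cyclopentane-1,3-dione; 2 N-(phenylsulfanyl)phthalimide
Product: 3 2-(phenylsulfanyl)cyclopentane-1,3-dione
Conditions: Et3N (10 mol %), CH2Cl2, 0 °C → rt
Reagents that add atoms: none
Why: Electrophilic sulfenylation of the enolised 1,3-dione at C2 by the N–S reagent, limited to the monosulfide by using one equivalent, installs the group that later blocks, locks and finally unsaturates C5.

Step 2
Reactants: 3 2-(phenylsulfanyl)cyclopentane-1,3-dione; 4 acrolein
Product: 5 3-[2,5-dioxo-1-(phenylsulfanyl)cyclopentyl]propanal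
Conditions: Et3N (5 mol %), MeCN, 0 °C → rt
Reagents that add atoms: none
Why: Michael addition of the acidic 2-substituted 1,3-dione to acrolein is a standard route to 2,2-disubstituted diones and creates the quaternary but still prochiral C5.

Step 3
Reactants: 5 3-[2,5-dioxo-1-(phenylsulfanyl)cyclopentyl]propanal
Product: 6 (1S,2R,5R)-2-hydroxy-5-(phenylsulfanyl)bicyclo[3.2.1]octane-6,8-dione (bridgeheads C9 and C5, ketones C1 and C4, C8–OH axial on the side of the C4 bridge)
Conditions: (2S,4R)-4-(tert-butyldiphenylsilyloxy)proline (20 mol %), MeCN, rt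
Reagents that add atoms: none
Why: Enamine-mediated enantiogroup-differentiating intramolecular aldol reaction (Hajos–Parrish-type desymmetrisation in its bridging, 6-enolendo mode), in which the catalyst condenses with one of the two enantiotopic ketones and the α-carbon C9 attacks the aldehyde, so that C5, C9 and the absolute configuration of the whole route are set by the catalyst, the axial C8 carbinol being the expected diastereomer.

Step 4
Reactants: 6 (1S,2R,5R)-2-hydroxy-5-(phenylsulfanyl)bicyclo[3.2.1]octane-6,8-dione
Product: 7 (1S,2R,5R)-6,8-dioxo-5-(phenylsulfanyl)bicyclo[3.2.1]octan-2-yl acetate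
Conditions: Ac2O, pyridine, DMAP (cat.), CH2Cl2, 0 °C → rt
Reagents that add atoms: acetic anhydride, CC(=O)OC(C)=O
Why: Acylation of the secondary alcohol protects the aldol unit against base-induced retro-aldol cleavage in step 5, and β-elimination of acetate is impossible because the intervening carbon C9 is a bridgehead.

Step 5
Reactants: 7 (1S,2R,5R)-6,8-dioxo-5-(phenylsulfanyl)bicyclo[3.2.1]octan-2-yl acetate
Product: 8 (1S,2R,5R)-2-acetoxy-8-oxo-5-(phenylsulfanyl)bicyclo[3.2.1]oct-6-en-6-yl trifluoromethanesulfonate (C1 enol triflate, C1=C10)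
Conditions: KN(SiMe3)2, THF, −78 °C; then PhNTf2, −78 → −40 °C
Reagents that add atoms: N-phenylbis(trifluoromethanesulfonimide), O=S(=O)(N(c1ccccc1)S(=O)(=O)C(F)(F)F)C(F)(F)F
Why: Kinetic enolate O-triflation is regiospecific because the C4 ketone lies between two bridgeheads and cannot enolise, so only the C1 ketone is deprotonated, towards C10.

Step 6
Reactants: 8 (1S,2R,5R)-2-acetoxy-8-oxo-5-(phenylsulfanyl)bicyclo[3.2.1]oct-6-en-6-yl trifluoromethanesulfonate
Product: 9 (1S,2R,5R)-6-methyl-8-oxo-5-(phenylsulfanyl)bicyclo[3.2.1]oct-6-en-2-yl acetate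
Conditions: MeZnCl, Pd(PPh3)4 (5 mol %), THF, rt → 40 °C
Reagents that add atoms: methylzinc chloride, C[Zn]Cl
Why: Negishi coupling of the alkenyl triflate with methylzinc chloride installs the C1 methyl group without adding to the ketone or the acetate.

Step 7
Reactants: 9 (1S,2R,5R)-6-methyl-8-oxo-5-(phenylsulfanyl)bicyclo[3.2.1]oct-6-en-2-yl acetate; 10 vinylmagnesium bromide
Product: 11 (1S,2R,5R,8R)-8-ethenyl-6-methyl-5-(phenylsulfanyl)bicyclo[3.2.1]oct-6-ene-2,8-diol (vinyl on C4 syn to the C1=C10 bridge)
Conditions: CH2=CHMgBr (4 equiv), THF, −78 → 0 °C; aq. NH4Cl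
Reagents that add atoms: none
Why: Grignard 1,2-addition to the strained, non-enolisable bridging ketone should occur from the open face above the C1=C10 olefin, the other face being screened by the axial hydrogen and acetoxy group of the three-carbon bridge (the selectivity known for 7-norbornenones), which places the vinyl group syn to that olefin as the rearrangement requires, while excess reagent cleaves the acetate.

Step 8
Reactants: 11 (1S,2R,5R,8R)-8-ethenyl-6-methyl-5-(phenylsulfanyl)bicyclo[3.2.1]oct-6-ene-2,8-diol
Product: 12 (1R,5R,8R)-8-ethenyl-8-hydroxy-6-methyl-5-(phenylsulfanyl)bicyclo[3.2.1]oct-6-en-2-one (C8 ketone next to the C9 bridgehead)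
Conditions: Dess–Martin periodinane, NaHCO3, CH2Cl2, 0 °C
Reagents that add atoms: none
Why: Dess–Martin oxidation converts the secondary alcohol into the C8 ketone under buffered, non-basic conditions, leaving the tertiary alcohol and the sulfide untouched and the β-hydroxy ketone intact until base is added.

Step 9
Reactants: 12 (1R,5R,8R)-8-ethenyl-8-hydroxy-6-methyl-5-(phenylsulfanyl)bicyclo[3.2.1]oct-6-en-2-one
Product: 13 cis-fused enedione 1α-methyl-5α-(phenylsulfanyl)bicyclo[5.3.0]dec-9-ene-4,8-dione (core numbering)
Conditions: KN(SiMe3)2 (1.1 equiv), 18-crown-6, THF, −78 → −20 °C; then AcOH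
Reagents that add atoms: none
Why: Deprotonation gives the tertiary potassium alkoxide, which should undergo an anionic oxy-Cope ([3,3]) rearrangement through the boat array C2=C3–C4–C9–C10=C1 that the bicycle enforces; the C4–C9 bond, a retro-aldol bond because C9 is alpha to the C8 ketone, breaks ahead of C1–C2 bond formation, and the resulting C3=C4 enolate is protonated on work-up. The closest known reaction type is the alkoxide-accelerated oxy-Cope rearrangement of syn-7-vinylnorbornen-7-ols to cis-hydrindenones, here in a carbonyl-assisted, asynchronous form whose limit is retro-aldol fragmentation followed by vinylogous Michael re-closure. The cyclopentanone ring closes in the six-centre boat transition state of the sigmatropic shift (formally a 5-endo-trig attack of the dienolate gamma-carbon C1 on the vinyl ketone, made feasible by the preorganised cage), whereas the seven-membered ring is not closed but unveiled by cleavage of the one-carbon bridge bond. The new quaternary centre C1 is set by suprafacial delivery of C2 to the olefin face that looks at the C4 bridge, so its configuration follows from the C5 bridgehead, which keeps all four bonds and cannot epimerise because it carries SPh instead of H; SPh and CH3 end up cis. The step needs regioselection between the two allylic bridgeheads (C4–C9 cleavage with bonding at the methyl-bearing C1, not C4–C5 cleavage with bonding at C10), and the C8 carbonyl secures it by turning the charge that develops at C9 into a dienolate, a far larger stabilisation than the alpha-thio allyl stabilisation available at C5.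

Step 10
Reactants: 13 cis-fused enedione 1α-methyl-5α-(phenylsulfanyl)bicyclo[5.3.0]dec-9-ene-4,8-dione
Product: 14 8-[dimethyl(phenyl)silyloxy]-1α-methyl-5α-(phenylsulfanyl)bicyclo[5.3.0]dec-8-en-4-one (core numbering)
Conditions: [(Ph3P)CuH]6 (3 mol %), PhMe2SiH, toluene, rt
Reagents that add atoms: dimethyl(phenyl)silane, C[SiH](C)c1ccccc1
Why: Copper hydride-catalysed conjugate hydrosilylation is selective for the enone over the hindered α-thio ketone and stores the regiodefined C8 enolate as its silyl ether, which fixes the future position of the C8=C9 olefin.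

Step 11
Reactants: 14 8-[dimethyl(phenyl)silyloxy]-1α-methyl-5α-(phenylsulfanyl)bicyclo[5.3.0]dec-8-en-4-one; 15 isopropylmagnesium chloride
Product: 16 8-[dimethyl(phenyl)silyloxy]-4β-isopropyl-1α-methyl-5α-(phenylsulfanyl)bicyclo[5.3.0]dec-8-en-4α-ol (core numbering)
Conditions: iPrMgCl (3 equiv), LaCl3·2LiCl, THF, −20 → 0 °C; pH 7 buffer
Reagents that add atoms: none
Why: Lanthanum-promoted Grignard 1,2-addition, which suppresses enolisation and reduction at hindered ketones, should take place anti to the large α-phenylsulfanyl group (Felkin–Anh control), that is from the β-face, giving the C4 carbinol with OH cis to SPh and to the angular methyl.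

Step 12
Reactants: 16 8-[dimethyl(phenyl)silyloxy]-4β-isopropyl-1α-methyl-5α-(phenylsulfanyl)bicyclo[5.3.0]dec-8-en-4α-ol
Product: 18 4α-hydroxy-4β-isopropyl-1α-methyl-5α-(phenylsulfanyl)bicyclo[5.3.0]dec-8-en-8-yl trifluoromethanesulfonate (core numbering), via lithium enolate 17 (not isolated)
Conditions: MeLi (2.2 equiv), THF, 0 °C; then PhNTf2, −78 → 0 °C
Reagents that add atoms: N-phenylbis(trifluoromethanesulfonimide), O=S(=O)(N(c1ccccc1)S(=O)(=O)C(F)(F)F)C(F)(F)F
Why: Methyllithium cleaves the silyl enol ether to the regiospecific lithium enolate (and deprotonates the alcohol), and O-triflation of that enolate gives the C8=C9 enol triflate, a latent methyl olefin that is too electron-poor to react with borane in step 14.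

Step 13
Reactants: 18 4α-hydroxy-4β-isopropyl-1α-methyl-5α-(phenylsulfanyl)bicyclo[5.3.0]dec-8-en-8-yl trifluoromethanesulfonate
Product: 20 4α-hydroxy-4β-isopropyl-1α-methylbicyclo[5.3.0]deca-5,8-dien-8-yl trifluoromethanesulfonate (core numbering), via sulfoxide 19 (not isolated)
Conditions: mCPBA (1.0 equiv), CH2Cl2, −78 °C; aq. NaHCO3 wash; then toluene, 90 °C
Reagents that add atoms: none
Why: Sulfide oxidation is much faster than epoxidation of the electron-poor olefin, and the thermal syn-elimination of the sulfoxide (sulfoxide pyrolysis) can take a hydrogen only from C6, so that the C5=C6 olefin forms regiospecifically.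

Step 14
Reactants: 20 4α-hydroxy-4β-isopropyl-1α-methylbicyclo[5.3.0]deca-5,8-dien-8-yl trifluoromethanesulfonate
Product: 22 trans-fused 4α,6β-dihydroxy-4β-isopropyl-1α-methyl-5β-H-bicyclo[5.3.0]dec-8-en-8-yl trifluoromethanesulfonate (core numbering), via alkylborane 21 (not isolated)
Conditions: BH3·THF, THF, 0 °C → rt; then H2O2, aq. NaHCO3, 0 °C → rt
Reagents that add atoms: hydrogen peroxide, OO
Why: Hydroboration–oxidation places boron on the less substituted C6 and adds H and B to the same face, which should be the β-face opposite the axial angular methyl as in steroidal 5-enes, so that the trans ring fusion (5β-H) and the 6β-hydroxyl are set in one event while the enol triflate stays inert.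

Step 15
Reactants: 22 trans-fused 4α,6β-dihydroxy-4β-isopropyl-1α-methyl-5β-H-bicyclo[5.3.0]dec-8-en-8-yl trifluoromethanesulfonate
Product: 23 jaeschkeanadiol, 4β-isopropyl-1α,8-dimethyl-5β-H-bicyclo[5.3.0]dec-8-ene-4α,6β-diol (core numbering)
Conditions: MeB(OH)2, Pd(dppf)Cl2 (5 mol %), K2CO3, dioxane/H2O, 70 °C
Reagents that add atoms: methylboronic acid, CB(O)O
Why: Suzuki–Miyaura methylation of the alkenyl triflate tolerates the free diol and turns the latent olefin into the trisubstituted C8=C9 double bond.

Step 16
Reactants: 23 jaeschkeanadiol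
Product: 24 8β,9β-epoxyjaeschkeanadiol (epoxide oxygen cis to the C6 hydroxyl)
Conditions: VO(acac)2 (5 mol %), tBuOOH, CH2Cl2, 0 °C → rt
Reagents that add atoms: tert-butyl hydroperoxide, CC(C)(C)OO
Why: Vanadium-catalysed hydroxyl-directed epoxidation of the homoallylic alcohol delivers oxygen to the olefin face of the secondary C6 hydroxyl, giving the 8β,9β-epoxide with the epoxide oxygen cis to the C6 oxygen.

Step 17
Reactants: 24 8β,9β-epoxyjaeschkeanadiol; 25 4-methoxybenzoyl chloride
Product: 26 target, 8β,9β-epoxyjaeschkeanadiol 6-(4-methoxybenzoate)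
Conditions: Et3N, DMAP (20 mol %), CH2Cl2, rt
Reagents that add atoms: none
Why: DMAP-catalysed acylation occurs only at the secondary C6 alcohol, the tertiary C4 alcohol being inert, and the amine-buffered medium spares the epoxide.

**Compound list**

1 | cyclopentane-1,3-dione | O=C1CCC(=O)C1 | starting material
2 | N-(phenylsulfanyl)phthalimide | O=C1N(Sc2ccccc2)C(=O)c2ccccc12 | starting material
3 | 2-(phenylsulfanyl)cyclopentane-1,3-dione | O=C1CCC(=O)C1Sc1ccccc1 | intermediate
4 | acrolein (prop-2-enal) | C=CC=O | starting material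
5 | 3-[2,5-dioxo-1-(phenylsulfanyl)cyclopentyl]propanal | O=CCCC1(Sc2ccccc2)C(=O)CCC1=O | intermediate
6 | (1S,2R,5R)-2-hydroxy-5-(phenylsulfanyl)bicyclo[3.2.1]octane-6,8-dione | O=C1C[C@H]2[C@H](O)CC[C@]1(Sc3ccccc3)C2=O | intermediate
7 | (1S,2R,5R)-6,8-dioxo-5-(phenylsulfanyl)bicyclo[3.2.1]octan-2-yl acetate | O=C1C[C@H]2[C@H](OC(C)=O)CC[C@]1(Sc3ccccc3)C2=O | intermediate
8 | (1S,2R,5R)-2-acetoxy-8-oxo-5-(phenylsulfanyl)bicyclo[3.2.1]oct-6-en-6-yl trifluoromethanesulfonate | FC(F)(F)S(=O)(=O)OC1=C[C@H]2[C@H](OC(C)=O)CC[C@]1(Sc3ccccc3)C2=O | intermediate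
9 | (1S,2R,5R)-6-methyl-8-oxo-5-(phenylsulfanyl)bicyclo[3.2.1]oct-6-en-2-yl acetate | CC1=C[C@H]2[C@H](OC(C)=O)CC[C@]1(Sc3ccccc3)C2=O | intermediate
10 | vinylmagnesium bromide | C=C[Mg]Br | starting material
11 | (1S,2R,5R,8R)-8-ethenyl-6-methyl-5-(phenylsulfanyl)bicyclo[3.2.1]oct-6-ene-2,8-diol | CC1=C[C@H]2[C@H](O)CC[C@]1(Sc3ccccc3)[C@@]2(O)C=C | intermediate
12 | (1R,5R,8R)-8-ethenyl-8-hydroxy-6-methyl-5-(phenylsulfanyl)bicyclo[3.2.1]oct-6-en-2-one | CC1=C[C@H]2C(=O)CC[C@]1(Sc3ccccc3)[C@@]2(O)C=C | intermediate
13 | cis-fused 1α-methyl-5α-(phenylsulfanyl)bicyclo[5.3.0]dec-9-ene-4,8-dione (core numbering) | C1CC(=O)C=C[C@@]2(C)CCC(=O)[C@@]12Sc3ccccc3 | intermediate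
14 | 8-[dimethyl(phenyl)silyloxy]-1α-methyl-5α-(phenylsulfanyl)bicyclo[5.3.0]dec-8-en-4-one (core numbering) | C1CC(O[Si](C)(C)c3ccccc3)=CC[C@@]2(C)CCC(=O)[C@@]12Sc4ccccc4 | intermediate
15 | isopropylmagnesium chloride | CC(C)[Mg]Cl | starting material
16 | 8-[dimethyl(phenyl)silyloxy]-4β-isopropyl-1α-methyl-5α-(phenylsulfanyl)bicyclo[5.3.0]dec-8-en-4α-ol (core numbering) | C1CC(O[Si](C)(C)c3ccccc3)=CC[C@@]2(C)CC[C@@](O)(C(C)C)[C@@]12Sc4ccccc4 | intermediate
17 | dilithium C4-alkoxide C8-enolate derived from 16 (not isolated) | C1CC([O-])=CC[C@@]2(C)CC[C@@]([O-])(C(C)C)[C@@]12Sc3ccccc3.[Li+].[Li+] | intermediate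
18 | 4α-hydroxy-4β-isopropyl-1α-methyl-5α-(phenylsulfanyl)bicyclo[5.3.0]dec-8-en-8-yl trifluoromethanesulfonate (core numbering) | C1CC(OS(=O)(=O)C(F)(F)F)=CC[C@@]2(C)CC[C@@](O)(C(C)C)[C@@]12Sc3ccccc3 | intermediate
19 | S-oxide of 18, both configurations at sulfur (not isolated) | C1CC(OS(=O)(=O)C(F)(F)F)=CC[C@@]2(C)CC[C@@](O)(C(C)C)[C@@]12S(=O)c3ccccc3 | intermediate
20 | 4α-hydroxy-4β-isopropyl-1α-methylbicyclo[5.3.0]deca-5,8-dien-8-yl trifluoromethanesulfonate (core numbering) | CC(C)[C@]1(O)CC[C@]2(C)CC=C(OS(=O)(=O)C(F)(F)F)CC=C12 | intermediate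
21 | 6β-boryl-5β-H adduct of 20 with the C4 oxygen as borinate (not isolated) | B[C@H]1CC(OS(=O)(=O)C(F)(F)F)=CC[C@@]2(C)CC[C@@](OB)(C(C)C)[C@H]12 | intermediate
22 | trans-fused 4α,6β-dihydroxy-4β-isopropyl-1α-methyl-5β-H-bicyclo[5.3.0]dec-8-en-8-yl trifluoromethanesulfonate (core numbering) | O[C@H]1CC(OS(=O)(=O)C(F)(F)F)=CC[C@@]2(C)CC[C@@](O)(C(C)C)[C@H]12 | intermediate
23 | jaeschkeanadiol, 4β-isopropyl-1α,8-dimethyl-5β-H-bicyclo[5.3.0]dec-8-ene-4α,6β-diol (core numbering) | O[C@H]1CC(C)=CC[C@@]2(C)CC[C@@](O)(C(C)C)[C@H]12 | intermediate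
24 | 8β,9β-epoxyjaeschkeanadiol | O[C@H]1C[C@@]2(C)O[C@H]2C[C@@]2(C)CC[C@@](O)(C(C)C)[C@H]12 | intermediate
25 | 4-methoxybenzoyl chloride | COc1ccc(C(=O)Cl)cc1 | starting material
26 | 8β,9β-epoxyjaeschkeanadiol 6-(4-methoxybenzoate) | COc1ccc(C(=O)O[C@H]2C[C@@]3(C)O[C@H]3C[C@@]3(C)CC[C@@](O)(C(C)C)[C@H]23)cc1 | target

**Totals and risks**

Total steps: 17. Longest linear sequence: 17 steps (1 to 26).

Steps most likely to fail:

Step 9. After the C4–C9 bond breaks, the ring-opened dienolate may relax out of the cage before C1–C2 bonding, or bond to C2 through its alpha-carbon C9 (a net 1,3-shift), so that the cage re-closure at C1 is lost. The fallback is a stepwise, Lewis-acid ring closure that sets out from 12. Catalytic DBU in CH2Cl2 at 0 °C should give the retro-aldol product 5-acryloyl-4-methyl-5-(phenylsulfanyl)cyclohept-3-en-1-one F1. TBSOTf/Et3N converts its only enolisable ketone into the conjugated tert-butyldimethylsilyl dienol ether F2. Me2AlCl (or TiCl4) in CH2Cl2 at −78 °C then activates the vinyl ketone for an intramolecular vinylogous Mukaiyama–Michael addition, which is gamma-selective for silyl dienol ethers and, being cationic in character, is not bound by the stereoelectronic limits of an anionic 5-endo closure. Aqueous work-up returns the route at 13.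

Step 14. The isopropyl group on the β-face of C4 may erode the facial preference set by the angular methyl, and the hindered trisubstituted olefin may react slowly. The fallback oxygenates C5/C6 before the isopropyl group is present and sets out from 14. CsF and PhNTf2 in DME give the keto enol triflate F3. mCPBA at −78 °C followed by heating in toluene gives, through the sulfoxide F4, the enone F5. Ketalisation with 1,2-bis(trimethylsilyloxy)ethane and catalytic TMSOTf at −78 °C, which keeps the olefin in place, gives the dioxolane F6. Hydroboration with BH3·THF, where only the angular methyl differentiates the olefin faces, gives the alkylborane F7 and, after H2O2, the hydroxy ketal F8. PPTS in aqueous acetone releases the trans-fused hydroxy ketone F9. Addition of iPrMgCl/LaCl3·2LiCl, which should occur anti to the axial angular methyl of the trans-fused ketone, returns the route at 22.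

Step 3. The catalyst may condense with the aldehyde instead of a ring ketone, or differentiate the two enantiotopic ketones poorly, giving low conversion or low enantiomeric purity. The fallback replaces catalytic desymmetrisation by racemic cyclisation and enzymatic kinetic resolution and sets out from 5. Pyrrolidine/AcOH (cat.) in MeCN gives the racemic ketol F10. Candida antarctica lipase B with vinyl acetate should then acylate the (2R)-configured alcohol, as the empirical selectivity rule for secondary alcohols predicts, and deliver the acetate directly, so that the route is rejoined at 7.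

**Further compounds**

F1 | step 9 | 5-acryloyl-4-methyl-5-(phenylsulfanyl)cyclohept-3-en-1-one (C5 configuration as in 12) | C=CC(=O)[C@@]1(Sc2ccccc2)CCC(=O)CC=C1C
F2 | step 9 | tert-butyldimethylsilyl dienol ether of F1 (C8–O–Si, C8=C9, C10=C1) | C=CC(=O)[C@@]1(Sc2ccccc2)CCC(O[Si](C)(C)C(C)(C)C)=CC=C1C
F3 | step 14 | 1α-methyl-4-oxo-5α-(phenylsulfanyl)bicyclo[5.3.0]dec-8-en-8-yl trifluoromethanesulfonate (core numbering) | C1CC(OS(=O)(=O)C(F)(F)F)=CC[C@@]2(C)CCC(=O)[C@@]12Sc3ccccc3
F4 | step 14 | S-oxide of F3 | C1CC(OS(=O)(=O)C(F)(F)F)=CC[C@@]2(C)CCC(=O)[C@@]12S(=O)c3ccccc3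
F5 | step 14 | 1α-methyl-4-oxobicyclo[5.3.0]deca-5,8-dien-8-yl trifluoromethanesulfonate (core numbering) | O=C1CC[C@]2(C)CC=C(OS(=O)(=O)C(F)(F)F)CC=C12
F6 | step 14 | ethylene ketal of F5 at C4 | C1COC2(O1)CC[C@]3(C)CC=C(OS(=O)(=O)C(F)(F)F)CC=C23
F7 | step 14 | 6β-boryl-5β-H adduct of F6 | B[C@H]1CC(OS(=O)(=O)C(F)(F)F)=CC[C@@]2(C)CCC3(OCCO3)[C@H]12
F8 | step 14 | 6β-hydroxy-5β-H ketal | O[C@H]1CC(OS(=O)(=O)C(F)(F)F)=CC[C@@]2(C)CCC3(OCCO3)[C@H]12
F9 | step 14 | trans-fused 6β-hydroxy-1α-methyl-4-oxo-5β-H-bicyclo[5.3.0]dec-8-en-8-yl trifluoromethanesulfonate (core numbering) | O[C@H]1CC(OS(=O)(=O)C(F)(F)F)=CC[C@@]2(C)CCC(=O)[C@H]12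
F10 | step 3 | racemic 6 (relative configuration as in 6) | O=C1CC2C(O)CCC1(Sc3ccccc3)C2=O
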